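The cyclohexane (C1 angelate, C3 methyl, C4 acetate, C6 side chain; side chain C7–C11) is disconnected at C1–C6. An intramolecular carbonyl-ene reaction of an acyclic (3S,4R)-4-alkoxycitronellal closes this bond, sets C1 and C6 in a chair with the C3 methyl equatorial, and unmasks the C1 hydroxyl next to a C7 isopropenyl group. The step exploits the homoallylic pattern O–C1–C6–C7 and the trans-diequatorial C1/C6, cis C1/C3 arrangement of the ring. Alcohol and alkene are then joined through an acrylate into a temporary δ-lactone (O1–C9) that relays configuration to C7 and delivers C9 as an acyl carbon.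

Key step: step 6

Remark: the locants C1–C11 and O1 (oxygen on C1) defined above are used throughout; (−)-Ipc is the isopinocampheyl group from (+)-α-pinene.

Step 1
Reactants: 1 4-methylpent-3-en-1-ol
Product: 2 4-methylpent-3-enal
Conditions: Dess–Martin periodinane, NaHCO3, CH2Cl2, 0 °C to rt; used as a solution
Reagents that add atoms: none
Why: Dess–Martin oxidation under buffered, non-basic conditions should give the β,γ-unsaturated aldehyde without migration of the alkene into conjugation.

Step 2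
Reactants: 2 4-methylpent-3-enal; 3 (E)-but-2-ene
Product: 7 (3S,4R)-3,7-dimethylocta-1,6-dien-4-ol, via (E)-crotylpotassium 4 (not isolated), via (E)-crotylbis(isopinocampheyl)borane 5 (not isolated), via bis(isopinocampheyl)borinate ester 6 (not isolated)
Conditions: 3, KOt-Bu, n-BuLi, THF, −78 to −45 °C; (−)-Ipc2BOMe, −78 °C; BF3·OEt2; then 2, −78 °C; NaOH, H2O2, rt
Reagents that add atoms: none
Why: Brown crotylboration through a closed Zimmerman–Traxler chair, in which the (E)-crotyl geometry should give the 3,4-anti relationship and the (−)-Ipc2B unit should direct addition to the Si face of the aldehyde (4R, 3S).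

Step 3
Reactants: 7 (3S,4R)-3,7-dimethylocta-1,6-dien-4-ol
Product: 8 1-({[(3S,4R)-3,7-dimethylocta-1,6-dien-4-yl]oxy}methyl)-4-methoxybenzene
Conditions: NaH, 4-methoxybenzyl chloride, n-Bu4NI (cat.), THF/DMF, 0 °C to rt
Reagents that add atoms: 4-methoxybenzyl chloride, COc1ccc(CCl)cc1
Why: Williamson etherification gives a PMB ether that is small enough to sit axial in step 6 and survives the Lewis acid and the organolithium used later.

Step 4
Reactants: 8 1-({[(3S,4R)-3,7-dimethylocta-1,6-dien-4-yl]oxy}methyl)-4-methoxybenzene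
Product: 10 (3S,4R)-4-[(4-methoxyphenyl)methoxy]-3,7-dimethyloct-6-en-1-ol, via B-alkyl-9-BBN adduct 9 (not isolated)
Conditions: 9-BBN, THF, 0 °C to rt; then NaOH, H2O2, 0 °C to rt
Reagents that add atoms: hydrogen peroxide, OO
Why: Hydroboration–oxidation, in which 9-BBN should add anti-Markovnikov to the monosubstituted vinyl group only and leave the trisubstituted alkene.

Step 5
Reactants: 10 (3S,4R)-4-[(4-methoxyphenyl)methoxy]-3,7-dimethyloct-6-en-1-ol
Product: 11 (3S,4R)-4-[(4-methoxyphenyl)methoxy]-3,7-dimethyloct-6-enal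
Conditions: Dess–Martin periodinane, NaHCO3, CH2Cl2, 0 °C to rt
Reagents that add atoms: none
Why: Dess–Martin oxidation of the primary alcohol; C2 is a methylene, so the C3 stereocentre is not at risk.

Step 6
Reactants: 11 (3S,4R)-4-[(4-methoxyphenyl)methoxy]-3,7-dimethyloct-6-enal
Product: 12 (1R,2S,4R,5S)-4-[(4-methoxyphenyl)methoxy]-5-methyl-2-(prop-1-en-2-yl)cyclohexan-1-ol
Conditions: Me2AlCl (1.5 equiv), CH2Cl2, −78 °C
Reagents that add atoms: none
Why: Me2AlCl activates the aldehyde and the C6=C7 alkene adds through a concerted, asynchronous six-centre ene transition state in which an allylic hydrogen of a C7 methyl passes to oxygen; this is the Type I intramolecular carbonyl-ene reaction known from citronellal to isopulegol. The cyclohexane closes by C1–C6 bond formation through a chair, with both π bonds exocyclic to the new ring (6-exo). C1 and C6 are set together by the chair that keeps the C3 methyl, the complexed carbonyl oxygen and the alkene equatorial, which should give the trans-diequatorial 1R,6S pair, cis-1,3 to the methyl. The step needs discrimination between this chair (C4–OPMB axial) and the alternative (C3 methyl axial, C4–OPMB equatorial) that leads to the 1S,6R diastereomer; the larger conformational energy of methyl (about 1.7 kcal/mol) against an alkoxy group (about 0.6–0.9) and the low temperature should secure it, and the minor diastereomer would be removed by chromatography. Regiochemistry of hydrogen transfer is not an issue because C7 carries two methyl groups, and Me2AlCl traps the product as its aluminium alkoxide, which suppresses Prins pathways.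

Step 7
Reactants: 12 (1R,2S,4R,5S)-4-[(4-methoxyphenyl)methoxy]-5-methyl-2-(prop-1-en-2-yl)cyclohexan-1-ol; 13 prop-2-enoyl chloride
Product: 14 (1R,2S,4R,5S)-4-[(4-methoxyphenyl)methoxy]-5-methyl-2-(prop-1-en-2-yl)cyclohexyl prop-2-enoate
Conditions: Et3N, DMAP (cat.), CH2Cl2, 0 °C
Reagents that add atoms: none
Why: O-acylation of the equatorial secondary alcohol with retention puts C8 and C9 on O1 as the second alkene for metathesis.

Step 8
Reactants: 14 (1R,2S,4R,5S)-4-[(4-methoxyphenyl)methoxy]-5-methyl-2-(prop-1-en-2-yl)cyclohexyl prop-2-enoate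
Product: 15 (4aS,6R,7S,8aR)-6-[(4-methoxyphenyl)methoxy]-4,7-dimethyl-4a,5,6,7,8,8a-hexahydro-2H-chromen-2-one
Conditions: Grubbs second-generation catalyst (5–10 mol %), toluene, high dilution, 80 °C
Reagents that add atoms: none
Why: Ring-closing metathesis of the acrylate with the 1,1-disubstituted alkene should expel ethylene and give the trans-fused 4-methyl-5,6-dihydropyran-2-one, a ring size and substitution pattern that this catalyst is known to close.

Step 9
Reactants: 15 (4aS,6R,7S,8aR)-6-[(4-methoxyphenyl)methoxy]-4,7-dimethyl-4a,5,6,7,8,8a-hexahydro-2H-chromen-2-one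
Product: 16 (4R,4aS,6R,7S,8aR)-6-[(4-methoxyphenyl)methoxy]-4,7-dimethyloctahydro-2H-chromen-2-one
Conditions: Cu(OAc)2·H2O (cat.), 1,2-bis(diphenylphosphino)benzene (cat.), (EtO)2MeSiH, t-BuOH, toluene, rt
Reagents that add atoms: none
Why: Copper hydride 1,4-reduction, in which hydride should reach C7 of the rigid trans-fused half-chair along the axial trajectory anti to the axial C6–H (the path to a chair enolate and the face not shielded by C6–H), so that the C7 methyl becomes equatorial, which is 7R.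

Step 10
Reactants: 16 (4R,4aS,6R,7S,8aR)-6-[(4-methoxyphenyl)methoxy]-4,7-dimethyloctahydro-2H-chromen-2-one; 17 1-bromo-2-methylprop-1-ene
Product: 20 (6R)-6-[(1S,2R,4S,5R)-2-hydroxy-5-[(4-methoxyphenyl)methoxy]-4-methylcyclohexyl]-2-methylhept-2-en-4-one, via (2-methylprop-1-enyl)lithium 18 (not isolated), via lithium lactolate 19 (not isolated)
Conditions: 17, t-BuLi (2 equiv), Et2O, −78 °C; then 16, THF, −78 °C; aq NH4Cl
Reagents that add atoms: none
Why: Bromine–lithium exchange and mono-addition of the alkenyllithium to the δ-lactone, whose tetrahedral lithium lactolate is stable at −78 °C and releases the δ-hydroxy enone (in equilibrium with its lactol) on work-up.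

Step 11
Reactants: 20 (6R)-6-[(1S,2R,4S,5R)-2-hydroxy-5-[(4-methoxyphenyl)methoxy]-4-methylcyclohexyl]-2-methylhept-2-en-4-one; 21 angelic acid
Product: 23 (1R,2S,4R,5S)-4-[(4-methoxyphenyl)methoxy]-5-methyl-2-[(2R)-6-methyl-4-oxohept-5-en-2-yl]cyclohexyl (2Z)-2-methylbut-2-enoate, via mixed trichlorobenzoic anhydride 22 (not isolated)
Conditions: 21, 2,4,6-trichlorobenzoyl chloride, Et3N, toluene, rt; then 20, 80 °C
Reagents that add atoms: none
Why: Yamaguchi esterification without DMAP, conditions under which angelates form with little Z to E isomerisation; the open hydroxy ketone tautomer is acylated with retention at C1.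

Step 12
Reactants: 23 (1R,2S,4R,5S)-4-[(4-methoxyphenyl)methoxy]-5-methyl-2-[(2R)-6-methyl-4-oxohept-5-en-2-yl]cyclohexyl (2Z)-2-methylbut-2-enoate
Product: 24 (1R,2S,4R,5S)-4-hydroxy-5-methyl-2-[(2R)-6-methyl-4-oxohept-5-en-2-yl]cyclohexyl (2Z)-2-methylbut-2-enoate
Conditions: DDQ, CH2Cl2/pH 7 buffer, 0 °C to rt
Reagents that add atoms: none
Why: Oxidative PMB cleavage by DDQ, done at the enone stage so that no oxidisable allylic alcohol is present; enone, angelate and C10=C11 should be inert.

Step 13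
Reactants: 24 (1R,2S,4R,5S)-4-hydroxy-5-methyl-2-[(2R)-6-methyl-4-oxohept-5-en-2-yl]cyclohexyl (2Z)-2-methylbut-2-enoate
Product: 25 (1R,2S,4R,5S)-4-hydroxy-2-[(2R,4R)-4-hydroxy-6-methylhept-5-en-2-yl]-5-methylcyclohexyl (2Z)-2-methylbut-2-enoate
Conditions: (S)-2-methyl-CBS-oxazaborolidine, catecholborane (excess), toluene, −78 °C; then MeOH
Reagents that add atoms: none
Why: Corey–Bakshi–Shibata reduction under reagent control, with the alkenyl group as the large and the C8 methylene as the small substituent, should give the 9R allylic alcohol; catecholborane at −78 °C leaves the ester and alkenes alone.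

Step 14
Reactants: 25 (1R,2S,4R,5S)-4-hydroxy-2-[(2R,4R)-4-hydroxy-6-methylhept-5-en-2-yl]-5-methylcyclohexyl (2Z)-2-methylbut-2-enoate
Product: 26 (1R,2S,4R,5S)-4-acetoxy-2-[(2R,4R)-4-acetoxy-6-methylhept-5-en-2-yl]-5-methylcyclohexyl (2Z)-2-methylbut-2-enoate
Conditions: Ac2O, pyridine, DMAP (cat.), CH2Cl2, rt
Reagents that add atoms: acetic anhydride, CC(=O)OC(C)=O
Why: DMAP-catalysed acetylation of both secondary alcohols with retention should give the target.

Compound list

1 | 4-methylpent-3-en-1-ol | CC(C)=CCCO | starting material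
2 | 4-methylpent-3-enal | CC(C)=CCC=O | intermediate
3 | (E)-but-2-ene | C/C=C/C | starting material
4 | (E)-but-2-en-1-ylpotassium | C/C=C/C[K] | intermediate (not isolated)
5 | [(E)-but-2-en-1-yl]bis[(−)-isopinocampheyl]borane | C/C=C/CB([C@@H]1C[C@@H]2C[C@H]([C@H]1C)C2(C)C)[C@@H]3C[C@@H]4C[C@H]([C@H]3C)C4(C)C | intermediate (not isolated)
6 | (3S,4R)-3,7-dimethylocta-1,6-dien-4-yl bis[(−)-isopinocampheyl]borinate | C=C[C@H](C)[C@H](OB([C@@H]1C[C@@H]2C[C@H]([C@H]1C)C2(C)C)[C@@H]3C[C@@H]4C[C@H]([C@H]3C)C4(C)C)CC=C(C)C | intermediate (not isolated)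
7 | (3S,4R)-3,7-dimethylocta-1,6-dien-4-ol | C=C[C@H](C)[C@H](O)CC=C(C)C | intermediate
8 | 1-({[(3S,4R)-3,7-dimethylocta-1,6-dien-4-yl]oxy}methyl)-4-methoxybenzene | C=C[C@H](C)[C@H](OCc1ccc(OC)cc1)CC=C(C)C | intermediate
9 | 9-[(3S,4R)-4-[(4-methoxyphenyl)methoxy]-3,7-dimethyloct-6-en-1-yl]-9-borabicyclo[3.3.1]nonane | C(C[C@H](C)[C@H](OCc1ccc(OC)cc1)CC=C(C)C)B2C3CCCC2CCC3 | intermediate (not isolated)
10 | (3S,4R)-4-[(4-methoxyphenyl)methoxy]-3,7-dimethyloct-6-en-1-ol | OCC[C@H](C)[C@H](OCc1ccc(OC)cc1)CC=C(C)C | intermediate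
11 | (3S,4R)-4-[(4-methoxyphenyl)methoxy]-3,7-dimethyloct-6-enal | O=CC[C@H](C)[C@H](OCc1ccc(OC)cc1)CC=C(C)C | intermediate
12 | (1R,2S,4R,5S)-4-[(4-methoxyphenyl)methoxy]-5-methyl-2-(prop-1-en-2-yl)cyclohexan-1-ol | O[C@@H]1C[C@H](C)[C@H](OCc2ccc(OC)cc2)C[C@H]1C(C)=C | intermediate
13 | prop-2-enoyl chloride (acryloyl chloride) | C=CC(=O)Cl | starting material
14 | (1R,2S,4R,5S)-4-[(4-methoxyphenyl)methoxy]-5-methyl-2-(prop-1-en-2-yl)cyclohexyl prop-2-enoate | C=CC(=O)O[C@@H]1C[C@H](C)[C@H](OCc2ccc(OC)cc2)C[C@H]1C(C)=C | intermediate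
15 | (4aS,6R,7S,8aR)-6-[(4-methoxyphenyl)methoxy]-4,7-dimethyl-4a,5,6,7,8,8a-hexahydro-2H-chromen-2-one (trans-fused unsaturated δ-lactone) | O1[C@@H]2C[C@H](C)[C@H](OCc3ccc(OC)cc3)C[C@H]2C(C)=CC1=O | intermediate
16 | (4R,4aS,6R,7S,8aR)-6-[(4-methoxyphenyl)methoxy]-4,7-dimethyloctahydro-2H-chromen-2-one | O1[C@@H]2C[C@H](C)[C@H](OCc3ccc(OC)cc3)C[C@H]2[C@H](C)CC1=O | intermediate
17 | 1-bromo-2-methylprop-1-ene | CC(C)=CBr | starting material
18 | (2-methylprop-1-en-1-yl)lithium | CC(C)=C[Li] | intermediate (not isolated)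
19 | lithium (4R,4aS,6R,7S,8aR)-6-[(4-methoxyphenyl)methoxy]-4,7-dimethyl-2-(2-methylprop-1-en-1-yl)octahydro-2H-chromen-2-olate (C2 epimers) | O1[C@@H]2C[C@H](C)[C@H](OCc3ccc(OC)cc3)C[C@H]2[C@H](C)CC1(O[Li])C=C(C)C | intermediate (not isolated)
20 | (6R)-6-[(1S,2R,4S,5R)-2-hydroxy-5-[(4-methoxyphenyl)methoxy]-4-methylcyclohexyl]-2-methylhept-2-en-4-one | O[C@@H]1C[C@H](C)[C@H](OCc2ccc(OC)cc2)C[C@H]1[C@H](C)CC(=O)C=C(C)C | intermediate
21 | angelic acid, (2Z)-2-methylbut-2-enoic acid | C/C=C(/C)C(=O)O | starting material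
22 | (2Z)-2-methylbut-2-enoic 2,4,6-trichlorobenzoic anhydride | C/C=C(/C)C(=O)OC(=O)c1c(Cl)cc(Cl)cc1Cl | intermediate (not isolated)
23 | (1R,2S,4R,5S)-4-[(4-methoxyphenyl)methoxy]-5-methyl-2-[(2R)-6-methyl-4-oxohept-5-en-2-yl]cyclohexyl (2Z)-2-methylbut-2-enoate | C/C=C(/C)C(=O)O[C@@H]1C[C@H](C)[C@H](OCc2ccc(OC)cc2)C[C@H]1[C@H](C)CC(=O)C=C(C)C | intermediate
24 | (1R,2S,4R,5S)-4-hydroxy-5-methyl-2-[(2R)-6-methyl-4-oxohept-5-en-2-yl]cyclohexyl (2Z)-2-methylbut-2-enoate | C/C=C(/C)C(=O)O[C@@H]1C[C@H](C)[C@H](O)C[C@H]1[C@H](C)CC(=O)C=C(C)C | intermediate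
25 | (1R,2S,4R,5S)-4-hydroxy-2-[(2R,4R)-4-hydroxy-6-methylhept-5-en-2-yl]-5-methylcyclohexyl (2Z)-2-methylbut-2-enoate | C/C=C(/C)C(=O)O[C@@H]1C[C@H](C)[C@H](O)C[C@H]1[C@H](C)C[C@H](C=C(C)C)O | intermediate
26 | (1R,2S,4R,5S)-4-acetoxy-2-[(2R,4R)-4-acetoxy-6-methylhept-5-en-2-yl]-5-methylcyclohexyl (2Z)-2-methylbut-2-enoate | C/C=C(/C)C(=O)O[C@@H]1C[C@H](C)[C@H](OC(C)=O)C[C@H]1[C@H](C)C[C@H](C=C(C)C)OC(C)=O | target

Total step count: 14. Longest linear sequence: 14 steps (1 to 26); 3, 13, 17 and 21 are purchased.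

Steps most likely to fail

Step 9. The risk is hydride delivery from the face syn to C6–H (poor facial selectivity), which would give the C7 epimer. The fallback sets out from 15 and comes back at 20. The lactone is opened with MeNHOMe·HCl and i-PrMgCl to the (2Z)-hydroxy Weinreb amide F1. A hydroxyl-directed hydrogenation with Crabtree's catalyst (H2, CH2Cl2) then gives the saturated amide F2: 1,3-allylic strain holds C6–H in the plane of the Z-alkene, and iridium bound to the C1 hydroxyl delivers hydrogen from that face. Addition of 18 (2 equiv) to F2 gives 20 without passing through 16.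

Step 6. The risk is insufficient discrimination between the two chair transition states, which would erode the relationship of C1/C6 to C3/C4, together with Prins-type ionisation. The fallback sets out from 11 and comes back at 12 and makes no new compound. It moves the source of stereocontrol from the substrate to the reagent: the cyclisation is run with a chiral Lewis acid known for asymmetric Type I carbonyl-ene closures of citronellal-type aldehydes (a stoichiometric BINOL–zinc reagent or a chiral chromium(III) Schiff-base catalyst), in the enantiomeric form matched with the C3 methyl, so that the aldehyde face is chosen by the ligand as well as by the ring conformation.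

Step 8. The risk is non-productive metathesis: the catalyst may engage only the acrylate and form dimers instead of closing onto the hindered 1,1-disubstituted alkene. The fallback sets out from 12 and comes back at 15. Esterification of 12 with diethylphosphonoacetic acid (DCC, DMAP) gives the phosphonoacetate F3. Ozonolysis of its isopropenyl group (O3, CH2Cl2, −78 °C; Me2S) gives the methyl ketone F4. An intramolecular Horner–Wadsworth–Emmons reaction under Masamune–Roush conditions (LiCl, i-Pr2NEt, MeCN) then forms the same C7=C8 bond.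

Further compounds

F1 | step 9 | (2Z)-3-[(1S,2R,4S,5R)-2-hydroxy-5-[(4-methoxyphenyl)methoxy]-4-methylcyclohexyl]-N-methoxy-N-methylbut-2-enamide | O[C@@H]1C[C@H](C)[C@H](OCc2ccc(OC)cc2)C[C@H]1/C(C)=C\C(=O)N(C)OC
F2 | step 9 | (3R)-3-[(1S,2R,4S,5R)-2-hydroxy-5-[(4-methoxyphenyl)methoxy]-4-methylcyclohexyl]-N-methoxy-N-methylbutanamide | O[C@@H]1C[C@H](C)[C@H](OCc2ccc(OC)cc2)C[C@H]1[C@H](C)CC(=O)N(C)OC
F0 | step 6 | none | none
F3 | step 8 | (1R,2S,4R,5S)-4-[(4-methoxyphenyl)methoxy]-5-methyl-2-(prop-1-en-2-yl)cyclohexyl 2-(diethoxyphosphoryl)acetate | CCOP(=O)(OCC)CC(=O)O[C@@H]1C[C@H](C)[C@H](OCc2ccc(OC)cc2)C[C@H]1C(C)=C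
F4 | step 8 | (1R,2R,4R,5S)-2-acetyl-4-[(4-methoxyphenyl)methoxy]-5-methylcyclohexyl 2-(diethoxyphosphoryl)acetate | CCOP(=O)(OCC)CC(=O)O[C@@H]1C[C@H](C)[C@H](OCc2ccc(OC)cc2)C[C@H]1C(C)=O
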